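**Retrosynthetic overview** (ring atoms in benzofuranone numbering: O1, C2, C3, C3a, C4–C7, C7a; ring A = cyclohexenone, ring B = dihydrofuran; side-chain atoms primed, C1' = carboxyl carbon, C10' = carbinol carbon, C11' = its methyl)
1. Endgame: the acid C1' comes from an allylic silyl ether and the carbinol C10'(OH)CH3 from a 2,2-disubstituted epoxide. Ring B is the only ring formed in the route, closed by O1–C7a vinylogous transetherification onto ring A, which is bought as 3-methoxycyclohexenone.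
2. Key disconnection: C2–C10' together with C3–C3a, in an enantioselective three-component conjunctive coupling of a geranylacetone-derived 2-lithio-1-alkene (C10' and chain), vinyl–B(pin) (C2 and C3) and a 2-bromo vinylogous ester (ring A).
3. Enabling feature: the array C3a(sp2, ring A)–C3H2–C2H(O)–C10'(CH3). An sp2 ring carbon, one methylene, an oxygen-bearing stereocentre and a carbon carrying a methyl group make up exactly the R(sp2)–CH2–CH(B)–C(=CH2)R' pattern that a vinylboron "ate" complex writes; the C–B bond is the latent C2–O1 bond and the =CH2 the latent C11' methyl.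
4. Stereocentres: C2 by the catalyst in the key step, C10' relayed from C2 by hydroxyl-directed erythro epoxidation, C5 by trivalent-manganese α'-acetoxylation and lipase resolution of ring A before the coupling.

Key step: step 8

Assumption: geranylacetone is used as the single 5E isomer, and the lipase of step 5 is one that hydrolyses the (R)-acetate; if the enzyme at hand prefers the (S)-acetate, the recovered (R)-acetate is cleaved with K2CO3/MeOH to the same alcohol 7.

**Step 1**
Reactants: 1 (E)-geranylacetone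
Product: 2 (5E,9E)-11-hydroxy-6,10-dimethylundeca-5,9-dien-2-one
Conditions: SeO2 (0.1 equiv), t-BuOOH (2 equiv), salicylic acid (0.1 equiv), CH2Cl2, rt
Reagents that add atoms: tert-butyl hydroperoxide, CC(C)(C)OO; selenium dioxide, O=[Se]=O
Why: Catalytic SeO2 allylic oxidation (ene reaction, then [2,3]-sigmatropic shift) should select the E-methyl group of the terminal isopropylidene unit, giving the E-allylic alcohol with the internal olefin and the ketone untouched.

**Step 2**
Reactants: 2 (5E,9E)-11-hydroxy-6,10-dimethylundeca-5,9-dien-2-one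
Product: 3 (5E,9E)-11-[(tert-butyldimethylsilyl)oxy]-6,10-dimethylundeca-5,9-dien-2-one
Conditions: TBSCl, imidazole, CH2Cl2, 0 °C to rt
Reagents that add atoms: tert-butyldimethylsilyl chloride, CC(C)(C)[Si](C)(C)Cl
Why: Standard silylation of a primary alcohol, which masks the hydroxyl against the alkyllithium of step 8.

**Step 3**
Reactants: 3 (5E,9E)-11-[(tert-butyldimethylsilyl)oxy]-6,10-dimethylundeca-5,9-dien-2-one
Product: 4 N'-[(2E,5E,9E)-11-[(tert-butyldimethylsilyl)oxy]-6,10-dimethylundeca-5,9-dien-2-ylidene]-2,4,6-tri(propan-2-yl)benzenesulfonohydrazide (trisylhydrazone of 3)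
Conditions: 2,4,6-triisopropylbenzenesulfonyl hydrazide, THF, 4 Å molecular sieves, rt (no acid)
Reagents that add atoms: 2,4,6-triisopropylbenzenesulfonyl hydrazide, CC(C)c1cc(C(C)C)c(S(=O)(=O)NN)c(C(C)C)c1
Why: Condensation of a methyl ketone with an arylsulfonyl hydrazide should give the E-hydrazone, and the hindered trisyl group prevents ortho-lithiation in the later Shapiro reaction.

**Step 4**
Reactants: 5 3-methoxycyclohex-2-en-1-one
Product: 6 (±)-4-methoxy-2-oxocyclohex-3-en-1-yl acetate (rac-6-acetoxy-3-methoxycyclohex-2-en-1-one)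
Conditions: Mn(OAc)3·2H2O (2.5 equiv), benzene, reflux (water separator)
Reagents that add atoms: manganese triacetate, CC(=O)[O-].CC(=O)[O-].CC(=O)[O-].[Mn+3]
Why: α'-Acetoxylation of an enone through the manganese enolate and acetate transfer; the vinylogous ester enolises only towards C6, the future C5 of the target.

**Step 5**
Reactants: 6 (±)-4-methoxy-2-oxocyclohex-3-en-1-yl acetate
Product: 7 (6R)-6-hydroxy-3-methoxycyclohex-2-en-1-one
Conditions: lipase (Burkholderia cepacia lipase, Amano PS), phosphate buffer pH 7, MTBE co-solvent, rt, stopped near half conversion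
Reagents that add atoms: none
Why: Enzymatic kinetic resolution by enantioselective ester hydrolysis; the lipase discriminates the enantiomers of the secondary acetate and thereby sets the C5 stereocentre of the target (R).

**Step 6**
Reactants: 7 (6R)-6-hydroxy-3-methoxycyclohex-2-en-1-one
Product: 8 (6R)-6-[(tert-butyldimethylsilyl)oxy]-3-methoxycyclohex-2-en-1-one
Conditions: TBSCl, imidazole, DMF, rt
Reagents that add atoms: tert-butyldimethylsilyl chloride, CC(C)(C)[Si](C)(C)Cl
Why: Standard silylation; the silyl ether blocks the ketol hydroxyl and shields the α-stereocentre from enolisation.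

**Step 7**
Reactants: 8 (6R)-6-[(tert-butyldimethylsilyl)oxy]-3-methoxycyclohex-2-en-1-one
Product: 9 (6R)-2-bromo-6-[(tert-butyldimethylsilyl)oxy]-3-methoxycyclohex-2-en-1-one
Conditions: N-bromosuccinimide, CH2Cl2, 0 °C, dark
Reagents that add atoms: N-bromosuccinimide, O=C1CCC(=O)N1Br
Why: Electrophilic bromination at the nucleophilic α-carbon of the vinylogous ester and loss of the proton should give the alkenyl bromide at the future C3a.

**Step 8**
Reactants: 4 trisylhydrazone of 3; 10 4,4,5,5-tetramethyl-2-vinyl-1,3,2-dioxaborolane (vinylboronic acid pinacol ester); 9 (6R)-2-bromo-6-[(tert-butyldimethylsilyl)oxy]-3-methoxycyclohex-2-en-1-one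
Product: 13 (6R)-6-[(tert-butyldimethylsilyl)oxy]-2-[(2S,6E,10E)-12-[(tert-butyldimethylsilyl)oxy]-7,11-dimethyl-3-methylidene-2-(4,4,5,5-tetramethyl-1,3,2-dioxaborolan-2-yl)dodeca-6,10-dien-1-yl]-3-methoxycyclohex-2-en-1-one, via alkenyllithium 11 (not isolated), via lithium bis(alkenyl)borate 12 (not isolated)
Conditions: 4, n-BuLi (2.05 equiv), THF, −78 to 0 °C; 10, −78 °C to rt; then 9, Pd(OAc)2 (3 mol %), Mandyphos, i.e. 1,1'-bis[bis(4-methoxy-3,5-dimethylphenyl)phosphino]-2,2'-bis[(dimethylamino)(phenyl)methyl]ferrocene (3.6 mol %, the enantiomer that gives 2S), NaOTf, THF, 60 °C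
Reagents that add atoms: none
Why: Shapiro fragmentation of the hydrazone dianion gives the 2-lithio-1-alkene 11, which adds to boron of 10 to give borate 12; zerovalent palladium inserts into the C–Br bond of 9, and the cationic divalent palladium alkenyl (bromide removed as NaBr) binds the unsubstituted vinyl group of 12 and triggers an anti 1,2-metalate shift of the 1,1-disubstituted alkenyl group from boron to carbon (C2–C10' bond), followed by C(sp3)–C(sp2) reductive elimination (C3–C3a bond). The closest known reaction is the palladium/Mandyphos-catalysed enantioselective conjunctive cross-coupling of bis(alkenyl)borates with alkenyl and aryl halides or triflates, which gives α-chiral allylboronates. No ring is closed. The new stereocentre C2 (the boron-bearing carbon) is set by the chiral bisphosphine on palladium through face-selective binding of the vinyl group, so it is catalyst-controlled and independent of the remote C5 silyloxy centre. The step needs activation of the vinyl group and not of the substituted alkenyl group, which the lower steric demand of the unsubstituted olefin for π-binding secures, leaving the 2-substituted alkenyl as the only migrating carbon group. It also needs the metalate shift to outrun direct Suzuki-type transmetalation, which the chelating ligand and the halide-free cationic palladium centre secure.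

**Step 9**
Reactants: 13 allylboronate from step 8
Product: 14 (6R)-6-[(tert-butyldimethylsilyl)oxy]-2-[(2S,6E,10E)-12-[(tert-butyldimethylsilyl)oxy]-2-hydroxy-7,11-dimethyl-3-methylidenedodeca-6,10-dien-1-yl]-3-methoxycyclohex-2-en-1-one
Conditions: NaBO3·4H2O, THF/H2O, rt
Reagents that add atoms: sodium perborate, O[B-]1(O)OO[B-](O)(O)OO1.[Na+].[Na+]
Why: Oxidation of the C–B bond by 1,2-shift of carbon from boron to oxygen proceeds with retention at C2, and the near-neutral perborate should leave the methoxy enone, the silyl ethers and the α-silyloxy ketone alone.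

**Step 10**
Reactants: 14 allylic alcohol from step 9
Product: 15 (6R)-6-[(tert-butyldimethylsilyl)oxy]-2-[(2S)-2-hydroxy-2-[(2R)-2-[(3E,7E)-9-[(tert-butyldimethylsilyl)oxy]-4,8-dimethylnona-3,7-dien-1-yl]oxiran-2-yl]ethyl]-3-methoxycyclohex-2-en-1-one
Conditions: VO(acac)2 (5 mol %), t-BuOOH (in decane, 1.5 equiv), CH2Cl2, 0 °C to rt
Reagents that add atoms: tert-butyl hydroperoxide, CC(C)(C)OO
Why: Vanadium-catalysed hydroxyl-directed epoxidation touches only the allylic olefin, and the vanadate ester transition state that minimises A(1,2) strain with the C10' substituent should give the erythro epoxy alcohol, which fixes C10' by 1,2-induction from C2.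

**Step 11**
Reactants: 15 epoxy alcohol from step 10
Product: 16 (2S,5R)-5-[(tert-butyldimethylsilyl)oxy]-2-[(2R)-2-[(3E,7E)-9-[(tert-butyldimethylsilyl)oxy]-4,8-dimethylnona-3,7-dien-1-yl]oxiran-2-yl]-3,5,6,7-tetrahydro-1-benzofuran-4(2H)-one
Conditions: PPTS (10 mol %), 4 Å molecular sieves, CH2Cl2, rt
Reagents that add atoms: none
Why: Acid-catalysed vinylogous transetherification: carbonyl protonation makes C7a an oxocarbenium-type carbon, the C2 hydroxyl adds (5-exo-trig with respect to the C=O+ bond) and methanol is lost, closing ring B with C2 unchanged because its C–O bond is never broken.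

**Step 12**
Reactants: 16 epoxide from step 11
Product: 18 (2S,5R)-5-[(tert-butyldimethylsilyl)oxy]-2-[(2S,5E,9E)-11-[(tert-butyldimethylsilyl)oxy]-2-hydroxy-6,10-dimethylundeca-5,9-dien-2-yl]-3,5,6,7-tetrahydro-1-benzofuran-4(2H)-one, via iodohydrin 17 (not isolated)
Conditions: LiI (3 equiv), AcOH (1.5 equiv), THF, 0 °C to rt; aqueous work-up; Bu3SnH (3 equiv), (PhSe)2 (0.1 equiv), AIBN (0.1 equiv), benzene, 80 °C
Reagents that add atoms: none
Why: SN2 opening by iodide at the unhindered epoxide CH2 leaves the C10'–O bond and its configuration intact, and radical-chain deiodination by Bu3SnH with PhSeH (formed from (PhSe)2) as fast hydrogen donor should quench the primary radical before 5-exo cyclisation onto the C6'=C7' olefin; no hydride is used, so the ring A ketone survives.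

**Step 13**
Reactants: 18 bis-silyl ether from step 12
Product: 19 (2S,5R)-2-[(2S,5E,9E)-2,11-dihydroxy-6,10-dimethylundeca-5,9-dien-2-yl]-5-hydroxy-3,5,6,7-tetrahydro-1-benzofuran-4(2H)-one
Conditions: HF·pyridine, pyridine, THF, 0 °C to rt
Reagents that add atoms: none
Why: Fluoride cleavage of both silyl ethers under buffered, non-basic conditions should avoid epimerisation of the α-hydroxy ketone at C5.

**Step 14**
Reactants: 19 triol from step 13
Product: 20 (2E,6E,10S)-10-hydroxy-10-[(2S,5R)-5-hydroxy-4-oxo-2,3,4,5,6,7-hexahydro-1-benzofuran-2-yl]-2,6-dimethylundeca-2,6-dienal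
Conditions: TEMPO (0.1 equiv), PhI(OAc)2 (1.2 equiv), CH2Cl2, rt
Reagents that add atoms: none
Why: Oxoammonium oxidation (TEMPO/PhI(OAc)2) is selective for the primary allylic alcohol over the secondary ketol and the tertiary alcohol and stops at the E-enal.

**Step 15**
Reactants: 20 enal from step 14
Product: 21 (2E,6E,10S)-10-hydroxy-10-[(2S,5R)-5-hydroxy-4-oxo-2,3,4,5,6,7-hexahydro-1-benzofuran-2-yl]-2,6-dimethylundeca-2,6-dienoic acid (target)
Conditions: NaClO2, NaH2PO4, 2-methyl-2-butene, t-BuOH/H2O, 0 °C to rt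
Reagents that add atoms: sodium chlorite, [Na+].[O-]Cl=O
Why: Pinnick oxidation of the enal by chlorous acid, with 2-methyl-2-butene scavenging HOCl so that the olefins, the ketol and the olefin geometry are preserved.

**Compound list**
1 | (E)-geranylacetone, (5E)-6,10-dimethylundeca-5,9-dien-2-one | CC(=O)CC/C=C(\C)CCC=C(C)C | starting material
2 | (5E,9E)-11-hydroxy-6,10-dimethylundeca-5,9-dien-2-one | CC(=O)CC/C=C(\C)CC/C=C(\C)CO | intermediate
3 | (5E,9E)-11-[(tert-butyldimethylsilyl)oxy]-6,10-dimethylundeca-5,9-dien-2-one | CC(=O)CC/C=C(\C)CC/C=C(\C)CO[Si](C)(C)C(C)(C)C | intermediate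
4 | trisylhydrazone of 3, N'-[(2E,5E,9E)-11-[(tert-butyldimethylsilyl)oxy]-6,10-dimethylundeca-5,9-dien-2-ylidene]-2,4,6-tri(propan-2-yl)benzenesulfonohydrazide | C/C(CC/C=C(\C)CC/C=C(\C)CO[Si](C)(C)C(C)(C)C)=N\NS(=O)(=O)c1c(C(C)C)cc(C(C)C)cc1C(C)C | intermediate
5 | 3-methoxycyclohex-2-en-1-one | COC1=CC(=O)CCC1 | starting material
6 | (±)-4-methoxy-2-oxocyclohex-3-en-1-yl acetate | COC1=CC(=O)C(OC(C)=O)CC1 | intermediate
7 | (6R)-6-hydroxy-3-methoxycyclohex-2-en-1-one | COC1=CC(=O)[C@H](O)CC1 | intermediate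
8 | (6R)-6-[(tert-butyldimethylsilyl)oxy]-3-methoxycyclohex-2-en-1-one | COC1=CC(=O)[C@H](O[Si](C)(C)C(C)(C)C)CC1 | intermediate
9 | (6R)-2-bromo-6-[(tert-butyldimethylsilyl)oxy]-3-methoxycyclohex-2-en-1-one | COC1=C(Br)C(=O)[C@H](O[Si](C)(C)C(C)(C)C)CC1 | intermediate
10 | 4,4,5,5-tetramethyl-2-vinyl-1,3,2-dioxaborolane | C=CB1OC(C)(C)C(C)(C)O1 | starting material
11 | [(5E,9E)-11-[(tert-butyldimethylsilyl)oxy]-6,10-dimethylundeca-1,5,9-trien-2-yl]lithium | [Li]C(=C)CC/C=C(\C)CC/C=C(\C)CO[Si](C)(C)C(C)(C)C | intermediate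
12 | lithium [(5E,9E)-11-[(tert-butyldimethylsilyl)oxy]-6,10-dimethylundeca-1,5,9-trien-2-yl](pinacolato)vinylborate | [Li+].C=C[B-]1(OC(C)(C)C(C)(C)O1)C(=C)CC/C=C(\C)CC/C=C(\C)CO[Si](C)(C)C(C)(C)C | intermediate
13 | (6R)-6-[(tert-butyldimethylsilyl)oxy]-2-[(2S,6E,10E)-12-[(tert-butyldimethylsilyl)oxy]-7,11-dimethyl-3-methylidene-2-(4,4,5,5-tetramethyl-1,3,2-dioxaborolan-2-yl)dodeca-6,10-dien-1-yl]-3-methoxycyclohex-2-en-1-one | COC1=C(C[C@H](B2OC(C)(C)C(C)(C)O2)C(=C)CC/C=C(\C)CC/C=C(\C)CO[Si](C)(C)C(C)(C)C)C(=O)[C@H](O[Si](C)(C)C(C)(C)C)CC1 | intermediate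
14 | (6R)-6-[(tert-butyldimethylsilyl)oxy]-2-[(2S,6E,10E)-12-[(tert-butyldimethylsilyl)oxy]-2-hydroxy-7,11-dimethyl-3-methylidenedodeca-6,10-dien-1-yl]-3-methoxycyclohex-2-en-1-one | COC1=C(C[C@H](O)C(=C)CC/C=C(\C)CC/C=C(\C)CO[Si](C)(C)C(C)(C)C)C(=O)[C@H](O[Si](C)(C)C(C)(C)C)CC1 | intermediate
15 | (6R)-6-[(tert-butyldimethylsilyl)oxy]-2-[(2S)-2-hydroxy-2-[(2R)-2-[(3E,7E)-9-[(tert-butyldimethylsilyl)oxy]-4,8-dimethylnona-3,7-dien-1-yl]oxiran-2-yl]ethyl]-3-methoxycyclohex-2-en-1-one | COC1=C(C[C@H](O)[C@@]2(CC/C=C(\C)CC/C=C(\C)CO[Si](C)(C)C(C)(C)C)CO2)C(=O)[C@H](O[Si](C)(C)C(C)(C)C)CC1 | intermediate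
16 | (2S,5R)-5-[(tert-butyldimethylsilyl)oxy]-2-[(2R)-2-[(3E,7E)-9-[(tert-butyldimethylsilyl)oxy]-4,8-dimethylnona-3,7-dien-1-yl]oxiran-2-yl]-3,5,6,7-tetrahydro-1-benzofuran-4(2H)-one | O=C1[C@H](O[Si](C)(C)C(C)(C)C)CCC2=C1C[C@H](O2)[C@@]3(CC/C=C(\C)CC/C=C(\C)CO[Si](C)(C)C(C)(C)C)CO3 | intermediate
17 | (2S,5R)-5-[(tert-butyldimethylsilyl)oxy]-2-[(2S,5E,9E)-11-[(tert-butyldimethylsilyl)oxy]-2-hydroxy-1-iodo-6,10-dimethylundeca-5,9-dien-2-yl]-3,5,6,7-tetrahydro-1-benzofuran-4(2H)-one | O=C1[C@H](O[Si](C)(C)C(C)(C)C)CCC2=C1C[C@H](O2)[C@](O)(CI)CC/C=C(\C)CC/C=C(\C)CO[Si](C)(C)C(C)(C)C | intermediate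
18 | (2S,5R)-5-[(tert-butyldimethylsilyl)oxy]-2-[(2S,5E,9E)-11-[(tert-butyldimethylsilyl)oxy]-2-hydroxy-6,10-dimethylundeca-5,9-dien-2-yl]-3,5,6,7-tetrahydro-1-benzofuran-4(2H)-one | O=C1[C@H](O[Si](C)(C)C(C)(C)C)CCC2=C1C[C@H](O2)[C@](O)(C)CC/C=C(\C)CC/C=C(\C)CO[Si](C)(C)C(C)(C)C | intermediate
19 | (2S,5R)-2-[(2S,5E,9E)-2,11-dihydroxy-6,10-dimethylundeca-5,9-dien-2-yl]-5-hydroxy-3,5,6,7-tetrahydro-1-benzofuran-4(2H)-one | O=C1[C@H](O)CCC2=C1C[C@H](O2)[C@](O)(C)CC/C=C(\C)CC/C=C(\C)CO | intermediate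
20 | (2E,6E,10S)-10-hydroxy-10-[(2S,5R)-5-hydroxy-4-oxo-2,3,4,5,6,7-hexahydro-1-benzofuran-2-yl]-2,6-dimethylundeca-2,6-dienal | O=C1[C@H](O)CCC2=C1C[C@H](O2)[C@](O)(C)CC/C=C(\C)CC/C=C(\C)C=O | intermediate
21 | (2E,6E,10S)-10-hydroxy-10-[(2S,5R)-5-hydroxy-4-oxo-2,3,4,5,6,7-hexahydro-1-benzofuran-2-yl]-2,6-dimethylundeca-2,6-dienoic acid | C/C(=C\CC[C@](C)(O)[C@@H]1CC2=C(CC[C@@H](O)C2=O)O1)CC/C=C(\C)C(=O)O | target

**Step count**
Total: 15 steps. Longest linear sequence: 12 steps (steps 4 to 15, from 5).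

**Steps most likely to fail**

Step 8. Direct Suzuki-type transmetalation of an alkenyl group may outrun the metalate shift, the lithium sulfinate left by the Shapiro reaction may bind and slow the cationic palladium centre, reductive elimination at the hindered α-keto alkenyl palladium may be slow, and facial selectivity at C2 may be eroded. The fallback uses two-component chemistry, sets out from 9 and 4 and returns at 14. Stille allylation of 9 (allyltributylstannane, Pd(PPh3)4) should give (6R)-6-[(tert-butyldimethylsilyl)oxy]-3-methoxy-2-(prop-2-en-1-yl)cyclohex-2-en-1-one F1. Lemieux–Johnson cleavage (OsO4 cat., NaIO4, 2,6-lutidine) should then give 2-[(5R)-5-[(tert-butyldimethylsilyl)oxy]-2-methoxy-6-oxocyclohex-1-en-1-yl]acetaldehyde F2. In parallel, Shapiro reaction of 4 with an iodine quench should give tert-butyl{[(2E,6E)-10-iodo-2,6-dimethylundeca-2,6,10-trien-1-yl]oxy}dimethylsilane F3. A catalytic asymmetric Nozaki–Hiyama–Kishi coupling of F3 with F2 (CrCl2, NiCl2, chiral sulfonamide ligand) forms the same C2–C10' bond and should give 14.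

Step 12. Iodide may attack the tertiary epoxide carbon, the epoxide may rearrange to an aldehyde under lithium assistance, and the primary radical may cyclise onto the neighbouring olefin during deiodination. The fallback sets out from 16 and returns at 18. Opening of the epoxide with sodium thiophenolate (PhSH, NaOH, MeOH) should give (2S,5R)-5-[(tert-butyldimethylsilyl)oxy]-2-[(2S,5E,9E)-11-[(tert-butyldimethylsilyl)oxy]-2-hydroxy-6,10-dimethyl-1-(phenylsulfanyl)undeca-5,9-dien-2-yl]-3,5,6,7-tetrahydro-1-benzofuran-4(2H)-one F4. Desulfurisation with acetone-deactivated Raney nickel (Ni) in ethanol, which generates no free carbon radical in solution and spares trisubstituted olefins, should give 18.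

Step 11. The acid may open or rearrange the 2,2-disubstituted epoxide before or during the vinylogous transetherification, or ring closure may stall. The fallback changes the order of events, sets out from 15 and returns at 18. Chelation-assisted opening of the epoxy alcohol with MgI2 (Et2O, −60 °C) should give (6R)-6-[(tert-butyldimethylsilyl)oxy]-2-[(2S,3S,6E,10E)-12-[(tert-butyldimethylsilyl)oxy]-2,3-dihydroxy-3-(iodomethyl)-7,11-dimethyldodeca-6,10-dien-1-yl]-3-methoxycyclohex-2-en-1-one F5. Deiodination (Bu3SnH, (PhSe)2 cat., AIBN) should give (6R)-6-[(tert-butyldimethylsilyl)oxy]-2-[(2S,3S,6E,10E)-12-[(tert-butyldimethylsilyl)oxy]-2,3-dihydroxy-3,7,11-trimethyldodeca-6,10-dien-1-yl]-3-methoxycyclohex-2-en-1-one F6. With no epoxide left, PPTS should close ring B through the less hindered secondary hydroxyl (five-membered ring) to give 18.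

**Further compounds**
F1 | step 8 | (6R)-6-[(tert-butyldimethylsilyl)oxy]-3-methoxy-2-(prop-2-en-1-yl)cyclohex-2-en-1-one | COC1=C(CC=C)C(=O)[C@H](O[Si](C)(C)C(C)(C)C)CC1
F2 | step 8 | 2-[(5R)-5-[(tert-butyldimethylsilyl)oxy]-2-methoxy-6-oxocyclohex-1-en-1-yl]acetaldehyde | COC1=C(CC=O)C(=O)[C@H](O[Si](C)(C)C(C)(C)C)CC1
F3 | step 8 | tert-butyl{[(2E,6E)-10-iodo-2,6-dimethylundeca-2,6,10-trien-1-yl]oxy}dimethylsilane | C=C(I)CC/C=C(\C)CC/C=C(\C)CO[Si](C)(C)C(C)(C)C
F4 | step 12 | (2S,5R)-5-[(tert-butyldimethylsilyl)oxy]-2-[(2S,5E,9E)-11-[(tert-butyldimethylsilyl)oxy]-2-hydroxy-6,10-dimethyl-1-(phenylsulfanyl)undeca-5,9-dien-2-yl]-3,5,6,7-tetrahydro-1-benzofuran-4(2H)-one | O=C1[C@H](O[Si](C)(C)C(C)(C)C)CCC2=C1C[C@H](O2)[C@](O)(CSc3ccccc3)CC/C=C(\C)CC/C=C(\C)CO[Si](C)(C)C(C)(C)C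
F5 | step 11 | (6R)-6-[(tert-butyldimethylsilyl)oxy]-2-[(2S,3S,6E,10E)-12-[(tert-butyldimethylsilyl)oxy]-2,3-dihydroxy-3-(iodomethyl)-7,11-dimethyldodeca-6,10-dien-1-yl]-3-methoxycyclohex-2-en-1-one | COC1=C(C[C@H](O)[C@](O)(CI)CC/C=C(\C)CC/C=C(\C)CO[Si](C)(C)C(C)(C)C)C(=O)[C@H](O[Si](C)(C)C(C)(C)C)CC1
F6 | step 11 | (6R)-6-[(tert-butyldimethylsilyl)oxy]-2-[(2S,3S,6E,10E)-12-[(tert-butyldimethylsilyl)oxy]-2,3-dihydroxy-3,7,11-trimethyldodeca-6,10-dien-1-yl]-3-methoxycyclohex-2-en-1-one | COC1=C(C[C@H](O)[C@](O)(C)CC/C=C(\C)CC/C=C(\C)CO[Si](C)(C)C(C)(C)C)C(=O)[C@H](O[Si](C)(C)C(C)(C)C)CC1
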